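**Plan**

1. Route numbering: ring C1 (angelate carbon), C2, C3 (methyl), C4 (ring acetate), C5 (CH2), C6; side chain C7 (CHMe), C8, C9 (acetate), C10=C11.
2. Retrosynthesis: the C1 angelate is removed, C1 goes back to a ketone and the C4 acetate to the epimeric alcohol. Ring bond C4–C5 is then cut: the cyclohexane oxygens at C1 and C4 are 1,4-related, so C4 (as an aldehyde carbon) and C5 (as the β-carbon of a C1 ketone/C6=C5 methylene enone) are both acceptor carbons and can be joined reductively through a samarium ketyl.
3. The open-chain keto aldehyde is cut at C6=C5 (Mannich methylenation), C7–CH3 (conjugate addition), C6=C7 (cross-metathesis), C1–C2 (Grignard acylation) and C8–C9 (allylboration).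
4. Forward: two two-step fragments (4 and 10) are joined by metathesis, methyl and methylene are added in one three-component operation, the only ring is closed in step 9, and the three oxygens are then adjusted.
5. Stereochemistry: C9 by reagent control (allylboration), C3 from the chiral pool, C7 by catalyst control, C4 and C6 in the ring closure, C4 then inverted as the acetate is installed, C1 by axial hydride delivery.

Key step: step 9

Remark: the antipode of the Josiphos ligand in step 6 is taken to be the one that adds methyl to the Re face of C7; this is assigned by analogy and would be checked on enone 11 first.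

**Step 1**
Reactants: 1 3-methylbut-2-enal
Product: 3 (R)-6-methylhepta-1,5-dien-4-ol, via borinate 2 (not isolated)
Conditions: B-allyldiisopinocampheylborane [from (−)-α-pinene], Et2O, −78 °C; then 3 M NaOH, 30% H2O2, 0 °C → rt
Reagents that add atoms: B-allyldiisopinocampheylborane derived from (−)-α-pinene, C=CCB([C@H]1C[C@H]2C[C@@H]([C@@H]1C)C2(C)C)[C@H]1C[C@H]2C[C@@H]([C@@H]1C)C2(C)C
Why: Brown asymmetric allylboration through a chair-like six-membered transition state; the isopinocampheyl groups should direct allyl transfer to the Re face of the aldehyde, which sets C9 as R by reagent control, and the enal reacts only by 1,2-addition.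

**Step 2**
Reactants: 3 (R)-6-methylhepta-1,5-dien-4-ol
Product: 4 (R)-6-methylhepta-1,5-dien-4-yl acetate
Conditions: Ac2O, pyridine, cat. DMAP, 0 °C → rt
Reagents that add atoms: acetic anhydride, CC(=O)OC(C)=O
Why: Standard DMAP-catalysed acetylation with retention at C9; this acetate is the C9 ester of the target and is carried to the end.

**Step 3**
Reactants: 5 (R)-3-bromo-2-methylpropan-1-ol
Product: 6 (R)-(3-bromo-2-methylpropoxy)(tert-butyl)dimethylsilane
Conditions: TBSCl, imidazole, CH2Cl2, 0 °C → rt
Reagents that add atoms: tert-butyldimethylsilyl chloride, CC(C)(C)[Si](C)(C)Cl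
Why: Standard silylation of the primary alcohol; the silyl ether masks the future C4 aldehyde through the organometallic steps, and the chiral-pool C3 centre is untouched.

**Step 4**
Reactants: 6 (R)-(3-bromo-2-methylpropoxy)(tert-butyl)dimethylsilane; 7 N-methoxy-N-methylacrylamide
Product: 10 (S)-6-(tert-butyldimethylsilyloxy)-5-methylhex-1-en-3-one, via Grignard reagent 8 (not isolated), via magnesium chelate 9 (not isolated)
Conditions: Mg turnings, cat. I2, THF, 40 °C; then added to 7, THF, −78 → 0 °C; inverse quench into cold 1 M HCl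
Reagents that add atoms: none
Why: Grignard formation and acylation of a Weinreb amide; the chelated tetrahedral adduct 9 survives until the acidic quench, so the vinyl ketone is released only on work-up and is not attacked a second time, and C3 (β to magnesium) cannot epimerise.

**Step 5**
Reactants: 4 (R)-6-methylhepta-1,5-dien-4-yl acetate; 10 (S)-6-(tert-butyldimethylsilyloxy)-5-methylhex-1-en-3-one
Product: 11 (4R,6E,10S)-11-(tert-butyldimethylsilyloxy)-2,10-dimethyl-8-oxoundeca-2,6-dien-4-yl acetate
Conditions: second-generation Hoveyda–Grubbs catalyst RuCl2(H2IMes)(=CH-C6H4-2-O-i-Pr) (5 mol %), CH2Cl2, 40 °C, 4 in excess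
Reagents that add atoms: none
Why: Olefin cross-metathesis of a reactive terminal alkene with an electron-poor vinyl ketone should give the E-enone, and the trisubstituted isobutenyl alkene is too hindered to take part.

**Step 6**
Reactants: 11 (4R,6E,10S)-11-(tert-butyldimethylsilyloxy)-2,10-dimethyl-8-oxoundeca-2,6-dien-4-yl acetate
Product: 15 (4R,6R,10S)-11-(tert-butyldimethylsilyloxy)-2,6,10-trimethyl-7-methylidene-8-oxoundec-2-en-4-yl acetate, via magnesium enolate 12 (not isolated), via Mannich base 13 (not isolated), via methiodide 14 (not isolated)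
Conditions: MeMgBr (1.2 equiv), CuBr·SMe2 (5 mol %), Josiphos ligand (6 mol %), t-BuOMe, −78 °C; then CH2=NMe2+ I− (2 equiv), CH2Cl2, −78 → 0 °C; work-up; MeI, CH2Cl2, rt; then aq. NaHCO3, rt
Reagents that add atoms: methylmagnesium bromide, C[Mg]Br; Eschenmoser's salt, C=[N+](C)C.[I-]
Why: Copper-catalysed asymmetric conjugate addition, Mannich trapping of the enolate and E1cB elimination in sequence; the monovalent copper–Josiphos complex should deliver methyl to the Re face of C7 (catalyst control, 7R), enolate 12 exists only toward C6 so aminomethylation is regiospecific there, and quaternisation followed by mild base expels trimethylamine to reveal the C5 methylene without touching C7 or C3.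

**Step 7**
Reactants: 15 (4R,6R,10S)-11-(tert-butyldimethylsilyloxy)-2,6,10-trimethyl-7-methylidene-8-oxoundec-2-en-4-yl acetate
Product: 16 (4R,6R,10S)-11-hydroxy-2,6,10-trimethyl-7-methylidene-8-oxoundec-2-en-4-yl acetate
Conditions: HF·pyridine, pyridine, THF, 0 °C → rt
Reagents that add atoms: none
Why: Fluoride-mediated desilylation under buffered conditions; acetate, enone and stereocentres should be unaffected, and any five-membered lactol form of the product reopens on oxidation.

**Step 8**
Reactants: 16 (4R,6R,10S)-11-hydroxy-2,6,10-trimethyl-7-methylidene-8-oxoundec-2-en-4-yl acetate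
Product: 17 (4R,6R,10S)-2,6,10-trimethyl-7-methylidene-8,11-dioxoundec-2-en-4-yl acetate
Conditions: Dess–Martin periodinane, pyridine, CH2Cl2, 0 °C; used at once
Reagents that add atoms: none
Why: Dess–Martin oxidation under buffered non-basic conditions gives the aldehyde without epimerising the adjacent C3 centre.

**Step 9**
Reactants: 17 (4R,6R,10S)-2,6,10-trimethyl-7-methylidene-8,11-dioxoundec-2-en-4-yl acetate
Product: 19 (4R,6R)-6-[(1S,4S,5S)-5-hydroxy-4-methyl-2-oxocyclohexyl]-2-methylhept-2-en-4-yl acetate, via samarium enolate 18 (not isolated)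
Conditions: SmI2 (2.5 equiv, 0.1 M in THF), t-BuOH (2 equiv), THF (0.01 M in 17), −78 → −20 °C; then sat. aq. NH4Cl
Reagents that add atoms: none
Why: SmI2 (divalent samarium) transfers one electron to the aldehyde of 17, the C4 ketyl radical adds to the unsubstituted terminus C5 of the C1/C6/C5 enone, and the α-keto radical at C6 takes up a second electron to give the trivalent samarium enolate 18, which t-BuOH protonates at C6. The closest known reaction type is the SmI2-mediated ketyl–olefin (aldehyde–enone) reductive cyclization, here a union of two acceptor carbons made possible by the 1,4-relation of the ring oxygens at C1 and C4. The six-membered ring closes in the 6-endo-trig mode, because attack at the CH2 terminus gives the ketone-stabilised radical, whereas the 5-exo alternative would have to attack the fully substituted C6 and leave a primary radical. C4 is controlled by a chair-like transition state with the C3 methyl group and the bulky samarium-bound ketyl oxygen both equatorial, which should give the C3/C4-trans (4S) alcohol; C6 is controlled by axial protonation of enolate 18 on the chair with C3-methyl equatorial, which places the side chain equatorial and trans to the C3 methyl group across the ring, the all-equatorial and also the thermodynamically preferred arrangement. The step needs chemoselectivity for ketyl addition over two-electron reduction of the enone, pinacol coupling and attack on the allylic acetate; the intramolecular trap, high dilution, low temperature and the absence of a palladium catalyst should secure it, and the C3 centre α to the aldehyde is not enolised under these non-basic conditions. The C4 hydroxyl group is thus formed on purpose with the configuration opposite to that of the target and is inverted in step 10.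

**Step 10**
Reactants: 19 (4R,6R)-6-[(1S,4S,5S)-5-hydroxy-4-methyl-2-oxocyclohexyl]-2-methylhept-2-en-4-yl acetate
Product: 20 (4R,6R)-6-[(1S,4S,5R)-5-acetoxy-4-methyl-2-oxocyclohexyl]-2-methylhept-2-en-4-yl acetate
Conditions: AcOH (3 equiv), PPh3 (2 equiv), DIAD (2 equiv), toluene, 0 °C → rt
Reagents that add atoms: acetic acid, CC(=O)O
Why: Mitsunobu reaction; the equatorial C4 alcohol is activated as an alkoxyphosphonium ion and displaced by acetate with inversion to give the axial (4R) acetate cis to the C3 methyl group, and an equatorial leaving group has no anti-periplanar β-hydrogen, which should disfavour elimination.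

**Step 11**
Reactants: 20 (4R,6R)-6-[(1S,4S,5R)-5-acetoxy-4-methyl-2-oxocyclohexyl]-2-methylhept-2-en-4-yl acetate
Product: 21 (4R,6R)-6-[(1S,2R,4S,5R)-5-acetoxy-2-hydroxy-4-methylcyclohexyl]-2-methylhept-2-en-4-yl acetate
Conditions: NaBH4, CeCl3·7H2O, MeOH, −78 °C
Reagents that add atoms: none
Why: Luche-type borohydride reduction; hydride should attack C1 axially (that face is flanked only by axial hydrogens at C3 and C5, while the equatorial path is crowded by the C6 side chain), giving the equatorial (1R) alcohol trans to the side chain, and the acetates do not react at this temperature.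

**Step 12**
Reactants: 21 (4R,6R)-6-[(1S,2R,4S,5R)-5-acetoxy-2-hydroxy-4-methylcyclohexyl]-2-methylhept-2-en-4-yl acetate; 22 (Z)-2-methylbut-2-enoic acid
Product: 24 (1R,2S,4R,5S)-4-acetoxy-2-[(2R,4R)-4-acetoxy-6-methylhept-5-en-2-yl]-5-methylcyclohexyl (Z)-2-methylbut-2-enoate, via mixed anhydride 23 (not isolated)
Conditions: 22, 2,4,6-trichlorobenzoyl chloride, Et3N, toluene, rt; then 21, toluene, 80 °C
Reagents that add atoms: none
Why: Yamaguchi-type esterification through mixed anhydride 23; the alcohol attacks the angeloyl carbonyl because the trichlorobenzoyl carbonyl is shielded by two ortho chlorines, and leaving out a nucleophilic amine catalyst avoids the addition–elimination that would isomerise the (Z)-angelate to the (E)-tiglate.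

**Compound list**

1 | 3-methylbut-2-enal | CC(C)=CC=O | starting material
2 | (R)-6-methylhepta-1,5-dien-4-yl diisopinocampheylborinate | C=CC[C@@H](OB([C@H]1C[C@H]2C[C@@H]([C@@H]1C)C2(C)C)[C@H]1C[C@H]2C[C@@H]([C@@H]1C)C2(C)C)C=C(C)C | intermediate
3 | (R)-6-methylhepta-1,5-dien-4-ol | C=CC[C@@H](O)C=C(C)C | intermediate
4 | (R)-6-methylhepta-1,5-dien-4-yl acetate | C=CC[C@H](C=C(C)C)OC(C)=O | intermediate
5 | (R)-3-bromo-2-methylpropan-1-ol | BrC[C@H](C)CO | starting material
6 | (R)-(3-bromo-2-methylpropoxy)(tert-butyl)dimethylsilane | BrC[C@H](C)CO[Si](C)(C)C(C)(C)C | intermediate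
7 | N-methoxy-N-methylacrylamide | C=CC(=O)N(C)OC | starting material
8 | [(R)-3-(tert-butyldimethylsilyloxy)-2-methylpropyl]magnesium bromide | Br[Mg]C[C@H](C)CO[Si](C)(C)C(C)(C)C | intermediate
9 | bromomagnesium (5S)-6-(tert-butyldimethylsilyloxy)-3-[methoxy(methyl)amino]-5-methylhex-1-en-3-olate | C=CC(O[Mg]Br)(N(C)OC)C[C@H](C)CO[Si](C)(C)C(C)(C)C | intermediate
10 | (S)-6-(tert-butyldimethylsilyloxy)-5-methylhex-1-en-3-one | C=CC(=O)C[C@H](C)CO[Si](C)(C)C(C)(C)C | intermediate
11 | (4R,6E,10S)-11-(tert-butyldimethylsilyloxy)-2,10-dimethyl-8-oxoundeca-2,6-dien-4-yl acetate | CC(C)(C)[Si](C)(C)OC[C@@H](C)CC(=O)/C=C/C[C@H](C=C(C)C)OC(C)=O | intermediate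
12 | (4R,6R,7Z,10S)-8-(bromomagnesiooxy)-11-(tert-butyldimethylsilyloxy)-2,6,10-trimethylundeca-2,7-dien-4-yl acetate | CC(C)(C)[Si](C)(C)OC[C@@H](C)C/C(O[Mg]Br)=C/[C@H](C)C[C@H](C=C(C)C)OC(C)=O | intermediate
13 | (4R,6R,10S)-11-(tert-butyldimethylsilyloxy)-7-[(dimethylamino)methyl]-2,6,10-trimethyl-8-oxoundec-2-en-4-yl acetate (both C7 epimers) | CC(C)(C)[Si](C)(C)OC[C@@H](C)CC(=O)C(CN(C)C)[C@H](C)C[C@H](C=C(C)C)OC(C)=O | intermediate
14 | trimethylammonium iodide (methiodide) of 13 | CC(C)(C)[Si](C)(C)OC[C@@H](C)CC(=O)C(C[N+](C)(C)C)[C@H](C)C[C@H](C=C(C)C)OC(C)=O.[I-] | intermediate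
15 | (4R,6R,10S)-11-(tert-butyldimethylsilyloxy)-2,6,10-trimethyl-7-methylidene-8-oxoundec-2-en-4-yl acetate | CC(C)(C)[Si](C)(C)OC[C@@H](C)CC(=O)C(=C)[C@H](C)C[C@H](C=C(C)C)OC(C)=O | intermediate
16 | (4R,6R,10S)-11-hydroxy-2,6,10-trimethyl-7-methylidene-8-oxoundec-2-en-4-yl acetate | OC[C@@H](C)CC(=O)C(=C)[C@H](C)C[C@H](C=C(C)C)OC(C)=O | intermediate
17 | (4R,6R,10S)-2,6,10-trimethyl-7-methylidene-8,11-dioxoundec-2-en-4-yl acetate | O=C[C@@H](C)CC(=O)C(=C)[C@H](C)C[C@H](C=C(C)C)OC(C)=O | intermediate
18 | bis(diiodosamarium) enolate-alkoxide of 19 (C1 enolate toward C6 and C4 alkoxide) | I[Sm](I)OC=1C[C@H](C)[C@@H](O[Sm](I)I)CC=1[C@H](C)C[C@H](C=C(C)C)OC(C)=O | intermediate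
19 | (4R,6R)-6-[(1S,4S,5S)-5-hydroxy-4-methyl-2-oxocyclohexyl]-2-methylhept-2-en-4-yl acetate | O=C1C[C@H](C)[C@@H](O)C[C@H]1[C@H](C)C[C@H](C=C(C)C)OC(C)=O | intermediate
20 | (4R,6R)-6-[(1S,4S,5R)-5-acetoxy-4-methyl-2-oxocyclohexyl]-2-methylhept-2-en-4-yl acetate | O=C1C[C@H](C)[C@H](OC(C)=O)C[C@H]1[C@H](C)C[C@H](C=C(C)C)OC(C)=O | intermediate
21 | (4R,6R)-6-[(1S,2R,4S,5R)-5-acetoxy-2-hydroxy-4-methylcyclohexyl]-2-methylhept-2-en-4-yl acetate | O[C@@H]1C[C@H](C)[C@H](OC(C)=O)C[C@H]1[C@H](C)C[C@H](C=C(C)C)OC(C)=O | intermediate
22 | (Z)-2-methylbut-2-enoic acid (angelic acid) | C/C=C(/C)C(=O)O | starting material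
23 | (Z)-2-methylbut-2-enoic 2,4,6-trichlorobenzoic anhydride | C/C=C(/C)C(=O)OC(=O)c1c(Cl)cc(Cl)cc1Cl | intermediate
24 | (1R,2S,4R,5S)-4-acetoxy-2-[(2R,4R)-4-acetoxy-6-methylhept-5-en-2-yl]-5-methylcyclohexyl (Z)-2-methylbut-2-enoate | C/C=C(/C)C(=O)O[C@@H]1C[C@H](C)[C@H](OC(C)=O)C[C@H]1[C@H](C)C[C@H](C=C(C)C)OC(C)=O | target

**Count**

Total steps: 12. Longest linear sequence: 10 steps (steps 1, 2, 5–12, or steps 3–12).

**Steps most likely to fail**

1. Step 9. Two-electron reduction of the enone may outrun ketyl addition, leading to simple saturation or an aldol-type five-membered ring, and the radical addition may show poor facial selectivity at C4. The fallback closes the same C4–C5 bond with an acyl radical instead of a ketyl. It sets out from aldehyde 17: irradiation at 390 nm with (n-Bu4N)4[W10O32] (2 mol %) in MeCN abstracts the aldehyde hydrogen, the C4 acyl radical should cyclise 6-endo onto C5, and the α-keto radical is given back a hydrogen atom by the reduced polyoxotungstate. This should give (4R,6R)-2-methyl-6-[(1S,4S)-4-methyl-2,5-dioxocyclohexyl]hept-2-en-4-yl acetate F1. LiBH(s-Bu)3 (1 equiv, THF, −78 °C) should then reduce the less hindered C4 carbonyl (its α-substituent is only a methyl group) from the equatorial side to the axial alcohol (4R,6R)-6-[(1S,4S,5R)-5-hydroxy-4-methyl-2-oxocyclohexyl]-2-methylhept-2-en-4-yl acetate F2, the C4 epimer of 19. Ac2O in pyridine converts F2 into 20, where the route is rejoined; step 10 is then not needed.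

2. Step 6. Capture of the magnesium enolate by the iminium salt may be incomplete; a proton quench then gives the β-methyl ketone, whose two α-CH2 groups can no longer be told apart, and a long one-pot sequence also gives the Grignard reagent time to attack the allylic acetate. The fallback separates the two bond formations. From enone 11 the same conjugate addition is quenched at −78 °C with Me3SiCl/Et3N, and the regiodefined silyl enol ether (4R,6R,7Z,10S)-11-(tert-butyldimethylsilyloxy)-2,6,10-trimethyl-8-(trimethylsilyloxy)undeca-2,7-dien-4-yl acetate F3 is isolated by non-aqueous work-up. A Mukaiyama-type Mannich reaction of F3 with Eschenmoser's salt in CH2Cl2 at room temperature gives Mannich base 13, where the route is rejoined (MeI, then NaHCO3, as in step 6).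

3. Step 10. The alkoxyphosphonium intermediate may eliminate to cyclohexenes, or the weakly acidic acetic acid may fail to displace at the hindered secondary centre. The fallback makes activation and displacement separate operations (Lattrell–Dax-type inversion). Alcohol 19 is converted with Tf2O and pyridine (CH2Cl2, −20 °C) into (4R,6R)-2-methyl-6-[(1S,4S,5S)-4-methyl-2-oxo-5-(trifluoromethylsulfonyloxy)cyclohexyl]hept-2-en-4-yl acetate F4, which is displaced with CsOAc and 18-crown-6 in toluene at room temperature with inversion to give 20, where the route is rejoined.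

**Further compounds**

F1 | step 9 | (4R,6R)-2-methyl-6-[(1S,4S)-4-methyl-2,5-dioxocyclohexyl]hept-2-en-4-yl acetate | O=C1C[C@H](C)C(=O)C[C@H]1[C@H](C)C[C@H](C=C(C)C)OC(C)=O
F2 | step 9 | (4R,6R)-6-[(1S,4S,5R)-5-hydroxy-4-methyl-2-oxocyclohexyl]-2-methylhept-2-en-4-yl acetate | O=C1C[C@H](C)[C@H](O)C[C@H]1[C@H](C)C[C@H](C=C(C)C)OC(C)=O
F3 | step 6 | (4R,6R,7Z,10S)-11-(tert-butyldimethylsilyloxy)-2,6,10-trimethyl-8-(trimethylsilyloxy)undeca-2,7-dien-4-yl acetate | CC(C)(C)[Si](C)(C)OC[C@@H](C)C/C(O[Si](C)(C)C)=C/[C@H](C)C[C@H](C=C(C)C)OC(C)=O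
F4 | step 10 | (4R,6R)-2-methyl-6-[(1S,4S,5S)-4-methyl-2-oxo-5-(trifluoromethylsulfonyloxy)cyclohexyl]hept-2-en-4-yl acetate | O=C1C[C@H](C)[C@@H](OS(=O)(=O)C(F)(F)F)C[C@H]1[C@H](C)C[C@H](C=C(C)C)OC(C)=O
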